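**Retrosynthetic overview**
1. Target 5 ⇒ 4 by removing the two C2–Br bonds (late bromination para to the 5-OH). Ring numbering: C1 carries the CH2 bridge.
2. 4 ⇒ 2 by the key disconnection: the two aryl C5–O bonds, made by ortho C–H oxygenation of each 2-bromophenol ring.
3. 2 ⇒ 1 by removing the two C3–Br bonds (one ortho-bromination per ring).
4. No ring is formed: both benzene rings and the CH2 bridge come intact from 1.

Assumption: the target has no stereocentre and is achiral, so it is made as drawn; 4,5-dichlorophthaloyl peroxide is taken as a separately prepared stock reagent (one operation from 4,5-dichlorophthaloyl chloride and Na2CO3·1.5H2O2, handled in solution behind a shield) and is not counted as a step.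

**Route**

Step 1
Reactants: 1 bis(4-hydroxyphenyl)methane
Product: 2 bis(3-bromo-4-hydroxyphenyl)methane
Conditions: NBS (2.05 equiv, portionwise), p-TsOH·H2O (10 mol%), MeOH, 0 °C → rt, dark
Reagents that add atoms: N-bromosuccinimide, O=C1CCC(=O)N1Br
Why: Electrophilic aromatic bromination; the para position is blocked by the CH2 bridge and the two ortho positions of each ring are equivalent, and acid-catalysed NBS in methanol is known to stop at mono-ortho-bromination of para-substituted phenols because the first bromine deactivates the ring.

Step 2
Reactants: 2 bis(3-bromo-4-hydroxyphenyl)methane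
Product: 4 bis(3-bromo-4,5-dihydroxyphenyl)methane, via bis(dichlorophthalate half-ester) 3 (not isolated)
Conditions: 4,5-dichlorophthaloyl peroxide (2.5 equiv), HFIP, 0 → 23 °C, Ar; then NaHCO3, MeOH/H2O, 40 °C, Ar; 1 M HCl work-up
Reagents that add atoms: 4,5-dichlorophthaloyl peroxide, O=C1OOC(=O)c2cc(Cl)c(Cl)cc12
Why: Proposed new method: a phenol-directed double ortho C–H acyloxylation in which the phenolic O–H hydrogen-bonds to a peroxide carbonyl and holds the weak O–O bond over C5, the only free ortho carbon (C3 carries Br, the para carbon carries CH2); O–O cleavage with C5–O bond formation (reverse-rebound diradical addition or polar attack of the ring on the O–O σ* orbital, both favoured by HFIP) gives a cyclohexadienone that rearomatises by hydrogen transfer to the departing carboxylate, so each ring becomes a catechol half-ester that is deactivated towards a second oxidation and never passes through an o-quinone (no quinone-methide tautomerism at the diarylmethane CH2), and the neighbouring carboxylate then assists mild hydrolysis to the free catechol; the closest known reaction types are arene C–H hydroxylation with phthaloyl peroxides and the ortho-benzoyloxylation of phenols with dibenzoyl peroxide, neither shown as a directed double oxygenation of an ortho-bromophenol pair.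

Step 3
Reactants: 4 bis(3-bromo-4,5-dihydroxyphenyl)methane
Product: 5 bis(2,3-dibromo-4,5-dihydroxyphenyl)methane
Conditions: Br2 (2.05 equiv), AcOH, 15 °C → rt
Reagents that add atoms: bromine, BrBr
Why: Electrophilic aromatic bromination; the 4-OH has no free ortho or para site left, so the 5-OH alone directs, and attack at C2 (para to it) beats C6 (ortho to it), as in the known second bromination of 5-bromovanillin-type rings, while two bromines per ring deactivate against a third.

**Compound list**
1 | bis(4-hydroxyphenyl)methane (4,4'-methylenediphenol), achiral | Oc1ccc(Cc2ccc(O)cc2)cc1 | starting material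
2 | bis(3-bromo-4-hydroxyphenyl)methane, achiral | Oc1ccc(Cc2ccc(O)c(Br)c2)cc1Br | intermediate
3 | bis[3-bromo-5-(2-carboxy-4,5-dichlorobenzoyloxy)-4-hydroxyphenyl]methane, achiral, not isolated | OC(=O)c1cc(Cl)c(Cl)cc1C(=O)Oc1cc(Cc2cc(OC(=O)c3cc(Cl)c(Cl)cc3C(O)=O)c(O)c(Br)c2)cc(Br)c1O | intermediate
4 | bis(3-bromo-4,5-dihydroxyphenyl)methane, achiral | Oc1cc(Cc2cc(O)c(O)c(Br)c2)cc(Br)c1O | intermediate
5 | bis(2,3-dibromo-4,5-dihydroxyphenyl)methane (CNP0260813.0), achiral | Oc1cc(Cc2cc(O)c(O)c(Br)c2Br)c(Br)c(Br)c1O | target

**Totals**
Total step count: 3. Longest linear sequence: 3.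

**Steps most likely to fail**

Step 2 (the proposed new oxygenation). The brominated phenol ring may be too electron-poor for the peroxide. Competing paths are O-acylation of the phenol, phenoxyl-radical coupling, and attack at the CH2 bridge or at C1. Fallback with known chemistry, setting out from compound 2 and coming back at compound 4: magnesium-mediated ortho-formylation (MgCl2, Et3N, paraformaldehyde, THF, reflux) puts a formyl group on the only free ortho carbon of each ring and gives bis(3-bromo-5-formyl-4-hydroxyphenyl)methane F1. Dakin oxidation (30% H2O2, aq. NaOH, rt, then acid) then converts each aldehyde by aryl migration into bis(3-bromo-5-formyloxy-4-hydroxyphenyl)methane F2, which is hydrolysed in the flask to 4. The C5–O bond is then made by the Dakin rearrangement; this sequence is well established for 2-bromophenol itself.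

Step 3 (final bromination of the free bis-catechol). Risks are some bromination at C6, over-bromination, oxidation of the catechol to an o-quinone, and ipso attack at C1 with cleavage of the bridge. Fallback, setting out from compound 4 and coming back at compound 5: exhaustive O-methylation (MeI, K2CO3, DMF) gives bis(3-bromo-4,5-dimethoxyphenyl)methane F3, which cannot be oxidised to a quinone. Bromination (Br2, AcOH, rt) goes para to the unhindered 5-OMe (the 4-OMe is twisted out of conjugation between Br and OMe) and gives bis(2,3-dibromo-4,5-dimethoxyphenyl)methane F4. BBr3 (CH2Cl2, −78 °C → rt) then cleaves the four methyl ethers to 5.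

Step 1 (mono-bromination of each ring). A statistical spread of mono-, di-, tri- and tetrabromides is possible and would need chromatography. Fallback, setting out from compound 1 and coming back at compound 2: self-limiting mono-nitration ortho to each hydroxyl (65% HNO3, AcOH, 10 °C) gives bis(4-hydroxy-3-nitrophenyl)methane F5. Hydrogenation (H2, 10% Pd/C, MeOH) gives bis(3-amino-4-hydroxyphenyl)methane F6. Diazotisation (NaNO2, 48% HBr, 0 °C) gives 5,5'-methylenebis(2-hydroxybenzenediazonium) dibromide F7, which is not isolated, and Sandmeyer bromination (CuBr, 48% HBr, 60 °C) gives 2 with exactly one bromine per ring. Sandmeyer yields on ortho-aminophenols are typically moderate.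

**Further compounds**
F1 | step 2 | bis(3-bromo-5-formyl-4-hydroxyphenyl)methane | O=Cc1cc(Cc2cc(Br)c(O)c(C=O)c2)cc(Br)c1O
F2 | step 2 | bis(3-bromo-5-formyloxy-4-hydroxyphenyl)methane | O=COc1cc(Cc2cc(Br)c(O)c(OC=O)c2)cc(Br)c1O
F3 | step 3 | bis(3-bromo-4,5-dimethoxyphenyl)methane | COc1cc(Cc2cc(OC)c(OC)c(Br)c2)cc(Br)c1OC
F4 | step 3 | bis(2,3-dibromo-4,5-dimethoxyphenyl)methane | COc1cc(Cc2cc(OC)c(OC)c(Br)c2Br)c(Br)c(Br)c1OC
F5 | step 1 | bis(4-hydroxy-3-nitrophenyl)methane | Oc1ccc(Cc2ccc(O)c([N+](=O)[O-])c2)cc1[N+](=O)[O-]
F6 | step 1 | bis(3-amino-4-hydroxyphenyl)methane | Nc1cc(Cc2ccc(O)c(N)c2)ccc1O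
F7 | step 1 | 5,5'-methylenebis(2-hydroxybenzenediazonium) dibromide | Oc1ccc(Cc2ccc(O)c([N+]#N)c2)cc1[N+]#N.[Br-].[Br-]
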